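**Retrosynthetic overview**
- The target comes from five-fold O-debenzylation of a pentabenzyl ether. The dodecanoyl group on ring D (the phloroglucinol ring) is put on late by bromination, lithiation and Weinreb acylation at the one kind of open ring D position.
- The C4–H bond comes from ionic hydrogenation of a 4-aryl-chroman-4-ol. Hydride enters trans to the C2 aryl group, so the 2,4-cis (2R,4R) relation follows from C2.
- Key disconnection: ring C (the pyran ring) is cut at C3–C4 and at O1–C8a. This gives a diaryl ketone (C4 as C=O, C8a as C–F) and a β-oxido alkyllithium made from an (S)-iodohydrin (O1–C2–C3, with C2 already set).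
- Enabling feature: C4 is a doubly benzylic carbon between ring A (through C4a) and ring D, and the ring oxygen O1 sits on C8a, ortho to C4a. C4 and C8a can therefore be a 1,3-bis-electrophile (benzophenone carbonyl plus ortho C–F) that matches the 1,3-bis-nucleophile C3/O1 of a 2-lithio-1-arylethanolate.
- Ring order: rings A, B and D are bought as arenes; ring C is the only ring formed (step 4). The ketone comes from a Friedel–Crafts acylation, the iodohydrin from a CBS reduction and halide exchange.

Key step: step 4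

Remark: ring A is the benzo ring of the chroman, ring B the 4-hydroxyphenyl group on C2, ring C the pyran ring and ring D the acylphloroglucinol ring; rotamers about the C4–ring D bond are taken to interconvert and are not treated as stereoisomers.

**Step 1**
Reactants: 1 1,3,5-tris(benzyloxy)benzene; 2 4-(benzyloxy)-2-fluorobenzoic acid
Product: 3 [4-(benzyloxy)-2-fluorophenyl][2,4,6-tris(benzyloxy)phenyl]methanone
Conditions: TFAA, cat. 85% H3PO4, CH2Cl2, 0 °C → rt
Reagents that add atoms: none
Why: Friedel–Crafts acylation through the mixed aroyl trifluoroacetate, which should acylate the very electron-rich, threefold-symmetric triether 1 at its only kind of C–H without a metal Lewis acid that would strip benzyl ethers, the new carbonyl then deactivating ring D against a second acylation.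

**Step 2**
Reactants: 4 1-[4-(benzyloxy)phenyl]-2-bromoethan-1-one
Product: 5 (1S)-1-[4-(benzyloxy)phenyl]-2-bromoethan-1-ol
Conditions: (S)-2-methyl-CBS-oxazaborolidine (10 mol %), BH3·SMe2, THF, 0 °C; MeOH
Reagents that add atoms: none
Why: Corey–Bakshi–Shibata reduction, in which the (S)-oxazaborolidine should deliver hydride to the ketone face that gives the (S)-bromohydrin (aryl as the large group, CH2Br as the small one), as known for phenacyl halides; this carbinol carbon becomes C2 of the target.

**Step 3**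
Reactants: 5 (1S)-1-[4-(benzyloxy)phenyl]-2-bromoethan-1-ol
Product: 6 (1S)-1-[4-(benzyloxy)phenyl]-2-iodoethan-1-ol
Conditions: NaI, acetone, rt, dark
Reagents that add atoms: sodium iodide, [Na+].[I-]
Why: Finkelstein halide exchange at the primary carbon, driven by precipitation of NaBr, should give the iodide needed for a fast iodine–lithium exchange, and the carbinol stereocenter is not touched.

**Step 4**
Reactants: 6 (1S)-1-[4-(benzyloxy)phenyl]-2-iodoethan-1-ol; 3 [4-(benzyloxy)-2-fluorophenyl][2,4,6-tris(benzyloxy)phenyl]methanone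
Product: 9 (2R)-7-(benzyloxy)-2-[4-(benzyloxy)phenyl]-4-[2,4,6-tris(benzyloxy)phenyl]-3,4-dihydro-2H-chromen-4-ol (both C4 epimers), via β-oxido alkyllithium 7 (not isolated), via dilithium 1,3-diolate 8 (not isolated)
Conditions: n-BuLi (1.0 equiv), Et2O, −78 °C; t-BuLi (2.0 equiv), −78 °C; 3 in THF, −78 → −20 °C; then KOt-Bu, DMPU, 60 °C; aq NH4Cl
Reagents that add atoms: none
Why: Deprotonation and iodine–lithium exchange should turn 6 into the β-oxido alkyllithium 7, which is held back from β-elimination at −78 °C because lithium oxide is a very poor leaving group; its carbanion (C3) adds to the non-enolisable carbonyl carbon of 3 (C4), and after cation exchange and warming the secondary alkoxide O1 displaces fluoride at C8a by intramolecular SNAr. The closest known reaction types are the addition of β-oxido organolithiums made from halohydrins to ketones to give 1,3-diols, and the base-mediated closure of 3-(2-fluorophenyl)propan-1-olates to chromans; here the two are run in one flask as a [3+3] annulation of a C3/O1 bis-nucleophile with a C4/C8a bis-electrophile. Ring C closes in the second stage by 6-exo attack of O1 on C8a through a six-membered Meisenheimer-type transition state; the alkoxide on C4 could reach C8a only through a four-membered ring and cannot compete. C2 comes unchanged from 6, since its C–O bond is never broken, and the new carbinol center C4 forms without control, which does not matter because step 5 makes it planar again. The step needs carbonyl addition to win over attack of the alkyllithium at the ketone-activated C–F bond, which the low temperature and the far higher carbonyl reactivity should secure, and it needs the C–F bond to survive until the alkoxide is activated, which the lithium counter-ion at −78 °C should secure.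

**Step 5**
Reactants: 9 (2R)-7-(benzyloxy)-2-[4-(benzyloxy)phenyl]-4-[2,4,6-tris(benzyloxy)phenyl]-3,4-dihydro-2H-chromen-4-ol
Product: 10 (2R,4R)-7-(benzyloxy)-2-[4-(benzyloxy)phenyl]-4-[2,4,6-tris(benzyloxy)phenyl]-3,4-dihydro-2H-chromene
Conditions: Et3SiH, TFA, CH2Cl2, −40 °C
Reagents that add atoms: none
Why: Ionic hydrogenation, in which TFA should ionise the tertiary carbinol to a C4 cation stabilised by ring D, by O1 (ortho) and by the 7-benzyloxy group (para), and Et3SiH should deliver hydride axially on the half-chair, syn to the axial C2–H and trans to the C2 aryl group, so that both C4 epimers of 9 converge on the 2,4-cis (4R) product with both aryl groups equatorial.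

**Step 6**
Reactants: 10 (2R,4R)-7-(benzyloxy)-2-[4-(benzyloxy)phenyl]-4-[2,4,6-tris(benzyloxy)phenyl]-3,4-dihydro-2H-chromene
Product: 11 (2R,4R)-7-(benzyloxy)-2-[4-(benzyloxy)phenyl]-4-[2,4,6-tris(benzyloxy)-3-bromophenyl]-3,4-dihydro-2H-chromene
Conditions: NBS (1.0 equiv), CH2Cl2, −78 → 0 °C, dark
Reagents that add atoms: N-bromosuccinimide, O=C1CCC(=O)N1Br
Why: Electrophilic aromatic bromination, which should take place only on ring D because a phloroglucinol triether is far more nucleophilic than the resorcinol-type ring A or the monoalkoxy ring B, and the two open ring D positions are equivalent, so one monobromide is expected.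

**Step 7**
Reactants: 12 dodecanoyl chloride; 13 N,O-dimethylhydroxylamine hydrochloride
Product: 14 N-methoxy-N-methyldodecanamide
Conditions: K2CO3, H2O–EtOAc, 0 °C → rt
Reagents that add atoms: none
Why: Schotten–Baumann N-acylation, a standard way to a Weinreb amide from an acid chloride.

**Step 8**
Reactants: 11 (2R,4R)-7-(benzyloxy)-2-[4-(benzyloxy)phenyl]-4-[2,4,6-tris(benzyloxy)-3-bromophenyl]-3,4-dihydro-2H-chromene; 14 N-methoxy-N-methyldodecanamide
Product: 16 1-{2,4,6-tris(benzyloxy)-3-[(2R,4R)-7-(benzyloxy)-2-[4-(benzyloxy)phenyl]-3,4-dihydro-2H-chromen-4-yl]phenyl}dodecan-1-one, via aryllithium 15 (not isolated)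
Conditions: n-BuLi (1.0 equiv), THF, −78 °C; 14, −78 → 0 °C; aq NH4Cl
Reagents that add atoms: none
Why: Bromine–lithium exchange followed by Weinreb ketone synthesis, in which the aryllithium flanked by two benzyloxy groups should add once to the amide and the chelated tetrahedral intermediate should hold until work-up; C2 and C4 are not involved.

**Step 9**
Reactants: 16 1-{2,4,6-tris(benzyloxy)-3-[(2R,4R)-7-(benzyloxy)-2-[4-(benzyloxy)phenyl]-3,4-dihydro-2H-chromen-4-yl]phenyl}dodecan-1-one
Product: 17 1-{2,4,6-trihydroxy-3-[(2R,4R)-7-hydroxy-2-(4-hydroxyphenyl)-3,4-dihydro-2H-chromen-4-yl]phenyl}dodecan-1-one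
Conditions: H2 (1 atm), 10% Pd/C, EtOAc–MeOH, rt
Reagents that add atoms: none
Why: Catalytic hydrogenolysis of the five O-benzyl ethers under neutral conditions, under which the cyclic benzylic C2–O1 bond and the hydrogen-bonded aryl ketone are expected to survive, as is usual for benzylated flavans and acylphloroglucinols.

**Compound list**
1 | 1,3,5-tris(benzyloxy)benzene | c1c(OCc2ccccc2)cc(OCc2ccccc2)cc1OCc1ccccc1 | starting material
2 | 4-(benzyloxy)-2-fluorobenzoic acid | OC(=O)c1ccc(OCc2ccccc2)cc1F | starting material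
3 | [4-(benzyloxy)-2-fluorophenyl][2,4,6-tris(benzyloxy)phenyl]methanone | O=C(c1ccc(OCc2ccccc2)cc1F)c1c(OCc2ccccc2)cc(OCc2ccccc2)cc1OCc1ccccc1 | intermediate
4 | 1-[4-(benzyloxy)phenyl]-2-bromoethan-1-one | O=C(CBr)c1ccc(OCc2ccccc2)cc1 | starting material
5 | (1S)-1-[4-(benzyloxy)phenyl]-2-bromoethan-1-ol | BrC[C@H](c1ccc(OCc2ccccc2)cc1)O | intermediate
6 | (1S)-1-[4-(benzyloxy)phenyl]-2-iodoethan-1-ol | IC[C@H](c1ccc(OCc2ccccc2)cc1)O | intermediate
7 | lithium (1R)-1-[4-(benzyloxy)phenyl]-2-lithioethan-1-olate (formed in the flask, not isolated) | [Li]C[C@H](c1ccc(OCc2ccccc2)cc1)O[Li] | intermediate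
8 | dilithium (1R)-3-[4-(benzyloxy)-2-fluorophenyl]-1-[4-(benzyloxy)phenyl]-3-[2,4,6-tris(benzyloxy)phenyl]propane-1,3-bis(olate), both C3 epimers (formed in the flask, not isolated) | [Li]OC(c1ccc(OCc2ccccc2)cc1F)(c1c(OCc2ccccc2)cc(OCc2ccccc2)cc1OCc1ccccc1)C[C@H](c1ccc(OCc2ccccc2)cc1)O[Li] | intermediate
9 | (2R)-7-(benzyloxy)-2-[4-(benzyloxy)phenyl]-4-[2,4,6-tris(benzyloxy)phenyl]-3,4-dihydro-2H-chromen-4-ol, both C4 epimers | OC1(c2c(OCc3ccccc3)cc(OCc3ccccc3)cc2OCc2ccccc2)C[C@H](c2ccc(OCc3ccccc3)cc2)Oc2cc(OCc3ccccc3)ccc21 | intermediate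
10 | (2R,4R)-7-(benzyloxy)-2-[4-(benzyloxy)phenyl]-4-[2,4,6-tris(benzyloxy)phenyl]-3,4-dihydro-2H-chromene | C(c1ccccc1)Oc1cc(OCc2ccccc2)c([C@@H]2C[C@H](c3ccc(OCc4ccccc4)cc3)Oc3cc(OCc4ccccc4)ccc32)c(OCc2ccccc2)c1 | intermediate
11 | (2R,4R)-7-(benzyloxy)-2-[4-(benzyloxy)phenyl]-4-[2,4,6-tris(benzyloxy)-3-bromophenyl]-3,4-dihydro-2H-chromene | C(c1ccccc1)Oc1c(Br)c(OCc2ccccc2)c([C@@H]2C[C@H](c3ccc(OCc4ccccc4)cc3)Oc3cc(OCc4ccccc4)ccc32)c(OCc2ccccc2)c1 | intermediate
12 | dodecanoyl chloride | CCCCCCCCCCCC(=O)Cl | starting material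
13 | N,O-dimethylhydroxylamine hydrochloride | Cl.CNOC | starting material
14 | N-methoxy-N-methyldodecanamide | CCCCCCCCCCCC(=O)N(C)OC | intermediate
15 | {2,4,6-tris(benzyloxy)-3-[(2R,4R)-7-(benzyloxy)-2-[4-(benzyloxy)phenyl]-3,4-dihydro-2H-chromen-4-yl]phenyl}lithium (formed in the flask, not isolated) | [Li]c1c(OCc2ccccc2)cc(OCc2ccccc2)c([C@@H]2C[C@H](c3ccc(OCc4ccccc4)cc3)Oc3cc(OCc4ccccc4)ccc32)c1OCc1ccccc1 | intermediate
16 | 1-{2,4,6-tris(benzyloxy)-3-[(2R,4R)-7-(benzyloxy)-2-[4-(benzyloxy)phenyl]-3,4-dihydro-2H-chromen-4-yl]phenyl}dodecan-1-one | CCCCCCCCCCCC(=O)c1c(OCc2ccccc2)cc(OCc2ccccc2)c([C@@H]2C[C@H](c3ccc(OCc4ccccc4)cc3)Oc3cc(OCc4ccccc4)ccc32)c1OCc1ccccc1 | intermediate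
17 | 1-{2,4,6-trihydroxy-3-[(2R,4R)-7-hydroxy-2-(4-hydroxyphenyl)-3,4-dihydro-2H-chromen-4-yl]phenyl}dodecan-1-one | CCCCCCCCCCCC(=O)c1c(O)cc(O)c([C@@H]2C[C@H](c3ccc(O)cc3)Oc3cc(O)ccc32)c1O | target

**Step count and risks**
Total step count: 9. Longest linear sequence: 7 steps (steps 2, 3, 4, 5, 6, 8, 9).

Steps most likely to fail:

1. Step 4. What may go wrong: loss of lithium oxide from 7 (β-elimination to the styrene) before it adds, or electron transfer to the crowded ketone in place of addition. Fallback, from 3 back to 9: the lithium enolate of commercial 1-[4-(benzyloxy)phenyl]ethan-1-one (LDA, THF, −78 °C; transmetalation with CeCl3 if the addition proves reversible) is added to 3 in an aldol addition to give the β-hydroxy ketone F1. CBS reduction of its aryl ketone with (S)-2-methyl-CBS-oxazaborolidine and BH3·SMe2 should give the (1R)-1,3-diol F2, which is the neutral form of 8. KOt-Bu in THF–DMPU at 60 °C should then close ring C by the same intramolecular SNAr to give 9.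

2. Step 5. What may go wrong: poor facial selectivity in the hydride capture of the C4 cation, or acid-induced ionisation of the C2–O1 bond with loss of the C2 configuration. Fallback, from 9 back to 10: dehydration with Burgess reagent (THF, rt) should give the (2R)-4-aryl-2H-chromene F3. Hydrogenation of its C3=C4 bond over PtO2 (H2, EtOAc), a catalyst that should leave O-benzyl ethers in place, should add hydrogen to the face away from the C2 aryl group and so give 10.

3. Step 8. What may go wrong: slow addition of the doubly ortho-substituted aryllithium to the amide, with proton transfer from the amide α-CH2 or from a benzylic OCH2 group taking over. Fallback, from 10 back to 16 (11 is then not needed): Vilsmeier–Haack formylation (POCl3, DMF, 0 °C → rt; aq NaOAc) should give the ring D aldehyde F4. Addition of undecylmagnesium bromide (THF, 0 °C) should give the secondary carbinol F5 as a mixture at the new carbinol carbon, and Dess–Martin periodinane (CH2Cl2, rt) should oxidise it to 16.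

**Further compounds**
F1 | step 4 | 3-[4-(benzyloxy)-2-fluorophenyl]-1-[4-(benzyloxy)phenyl]-3-hydroxy-3-[2,4,6-tris(benzyloxy)phenyl]propan-1-one | O=C(CC(O)(c1ccc(OCc2ccccc2)cc1F)c1c(OCc2ccccc2)cc(OCc2ccccc2)cc1OCc1ccccc1)c1ccc(OCc2ccccc2)cc1
F2 | step 4 | (1R)-3-[4-(benzyloxy)-2-fluorophenyl]-1-[4-(benzyloxy)phenyl]-3-[2,4,6-tris(benzyloxy)phenyl]propane-1,3-diol | OC(c1ccc(OCc2ccccc2)cc1F)(c1c(OCc2ccccc2)cc(OCc2ccccc2)cc1OCc1ccccc1)C[C@H](c1ccc(OCc2ccccc2)cc1)O
F3 | step 5 | (2R)-7-(benzyloxy)-2-[4-(benzyloxy)phenyl]-4-[2,4,6-tris(benzyloxy)phenyl]-2H-chromene | C1(c2c(OCc3ccccc3)cc(OCc3ccccc3)cc2OCc2ccccc2)=C[C@H](c2ccc(OCc3ccccc3)cc2)Oc2cc(OCc3ccccc3)ccc21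
F4 | step 8 | 2,4,6-tris(benzyloxy)-3-[(2R,4R)-7-(benzyloxy)-2-[4-(benzyloxy)phenyl]-3,4-dihydro-2H-chromen-4-yl]benzaldehyde | O=Cc1c(OCc2ccccc2)cc(OCc2ccccc2)c([C@@H]2C[C@H](c3ccc(OCc4ccccc4)cc3)Oc3cc(OCc4ccccc4)ccc32)c1OCc1ccccc1
F5 | step 8 | 1-{2,4,6-tris(benzyloxy)-3-[(2R,4R)-7-(benzyloxy)-2-[4-(benzyloxy)phenyl]-3,4-dihydro-2H-chromen-4-yl]phenyl}dodecan-1-ol | CCCCCCCCCCCC(O)c1c(OCc2ccccc2)cc(OCc2ccccc2)c([C@@H]2C[C@H](c3ccc(OCc4ccccc4)cc3)Oc3cc(OCc4ccccc4)ccc32)c1OCc1ccccc1
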